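**Retrosynthetic overview**
1. The ten-membered ring is closed last across C2–C3 by ring-closing metathesis of two vinyl oxiranes, followed by diimide saturation; tiglate (C8) and acetate (C13) are already in place.
2. The butenolide is made just before by oxidative lactonisation of a 2-alkylidenepropane-1,3-diol (C7=C11 carrying two CH2OH arms): the arm cis to C6-OH becomes C12, the other becomes C13.
3. Key union: a gem-dibromo-olefin linchpin (C7, C11, C12, C13; fragment B) is lithiated twice and joined first to epoxy aldehyde fragment A (C3–C6, sets C6) and then to epoxy Weinreb amide fragment C (C8–C10, C1, C2); C8 is then set by CBS reduction.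
4. Both cis-oxiranes come from Sharpless epoxidation of (Z)-allylic alcohols with opposite tartrates; ring order: two oxiranes (in the fragments), then butenolide, then the ten-membered carbocycle.

Assumption: locants C1–C15 in the explanations follow germacrane numbering of the target (C14 = methyl on C10, C15 = methyl on C4, C12 = lactone carbonyl, C13 = CH2OAc); compounds 1, 5, 10 and 13 are taken as commercial.

**Fragment A**

Step 1
Reactants: 1 (2Z)-3-methylpent-2-en-4-yn-1-ol
Product: 2 (2Z)-3-methylpenta-2,4-dien-1-ol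
Conditions: H2 (1 atm), Pd/CaCO3 poisoned with Pb(OAc)2 (Lindlar catalyst), quinoline, EtOAc, rt, stopped after 1 equiv H2
Reagents that add atoms: none
Why: Lindlar semi-hydrogenation reduces the terminal alkyne to a vinyl group and leaves the (Z)-trisubstituted alkene and its geometry untouched.

Step 2
Reactants: 2 (2Z)-3-methylpenta-2,4-dien-1-ol
Product: 3 [(2R,3S)-3-ethenyl-3-methyloxiran-2-yl]methanol
Conditions: Ti(OiPr)4 (10 mol%), D-(−)-diisopropyl tartrate (12 mol%), t-BuOOH, 4 Å MS, CH2Cl2, −20 °C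
Reagents that add atoms: tert-butyl hydroperoxide CC(C)(C)OO
Why: Sharpless asymmetric epoxidation attacks only the allylic-alcohol double bond, the D-tartrate ligand giving C5 (R) and C4 (S), and the Z geometry becomes the cis relationship of CH2OH and vinyl on the oxirane.

Step 3
Reactants: 3 [(2R,3S)-3-ethenyl-3-methyloxiran-2-yl]methanol
Product: 4 (2S,3S)-3-ethenyl-3-methyloxirane-2-carbaldehyde
Conditions: Dess–Martin periodinane, NaHCO3, CH2Cl2, 0 °C to rt; used as a solution
Reagents that add atoms: none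
Why: Buffered Dess–Martin oxidation gives the epoxy aldehyde without acid or base that could open the tertiary vinyl oxirane (the descriptor at C5 changes only because CHO outranks C4).

**Fragment B**

Step 4
Reactants: 5 2-methylidenepropane-1,3-diol
Product: 6 2-methylidenepropane-1,3-diol bis(tert-butyldimethylsilyl) ether
Conditions: TBSCl (2.2 equiv), imidazole, DMF, rt
Reagents that add atoms: tert-butyldimethylsilyl chloride CC(C)(C)[Si](C)(C)Cl
Why: Standard silylation of both primary alcohols gives arms that survive the later organolithium steps.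

Step 5
Reactants: 6 2-methylidenepropane-1,3-diol bis(tert-butyldimethylsilyl) ether
Product: 8 1,3-bis(tert-butyldimethylsilyloxy)propan-2-one, via ozonide 7 (not isolated)
Conditions: O3, CH2Cl2, −78 °C; then Me2S, −78 °C to rt
Reagents that add atoms: ozone [O-][O+]=O
Why: Ozonolysis with reductive work-up cleaves the 1,1-disubstituted alkene to the symmetrical ketone.

Step 6
Reactants: 8 1,3-bis(tert-butyldimethylsilyloxy)propan-2-one
Product: 9 1,1-dibromo-2,2-bis[(tert-butyldimethylsilyloxy)methyl]ethene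
Conditions: CBr4 (2 equiv), PPh3 (4 equiv), CH2Cl2, 0 °C to rt
Reagents that add atoms: carbon tetrabromide BrC(Br)(Br)Br
Why: Ramirez dibromo-olefination (the first stage of a Corey–Fuchs sequence) works on this electron-poor α,α'-dialkoxy ketone and gives a linchpin whose two identical arms remove any alkene-geometry problem.

**Fragment C**

Step 7
Reactants: 10 but-2-yn-1-ol
Product: 12 (2Z)-3-iodobut-2-en-1-ol, via cyclic alkenylalanate 11 (not isolated)
Conditions: NaAlH2(OCH2CH2OMe)2, Et2O, 0 °C to rt; then I2, THF, −78 °C to 0 °C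
Reagents that add atoms: iodine II
Why: Alkoxide-directed trans-hydroalumination places aluminium on C3 in a five-membered chelate, and iodinolysis with retention gives the (Z)-iodide with iodine cis to CH2OH.

Step 8
Reactants: 12 (2Z)-3-iodobut-2-en-1-ol; 13 2-bromo-N-methoxy-N-methylacetamide
Product: 15 (3Z)-5-hydroxy-N-methoxy-N,3-dimethylpent-3-enamide, via Reformatsky zinc reagent 14 (not isolated)
Conditions: 13, activated Zn dust, THF, rt; then 12 (0.4 equiv relative to 14), Pd(PPh3)4 (5 mol%), THF, 45 °C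
Reagents that add atoms: none
Why: Negishi-type cross-coupling of the Reformatsky reagent with the alkenyl iodide forms the C9–C10 bond with retention of the Z geometry (excess zinc reagent absorbs the free hydroxyl).

Step 9
Reactants: 15 (3Z)-5-hydroxy-N-methoxy-N,3-dimethylpent-3-enamide
Product: 16 2-[(2R,3S)-3-(hydroxymethyl)-2-methyloxiran-2-yl]-N-methoxy-N-methylacetamide
Conditions: Ti(OiPr)4 (1.0 equiv), L-(+)-diisopropyl tartrate (1.2 equiv), t-BuOOH, 4 Å MS, CH2Cl2, −25 °C
Reagents that add atoms: tert-butyl hydroperoxide CC(C)(C)OO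
Why: Sharpless asymmetric epoxidation with the tartrate enantiomeric to that of step 2 sets C1 (S) and C10 (R), and the Z-alkene gives the cis-oxirane.

Step 10
Reactants: 16 2-[(2R,3S)-3-(hydroxymethyl)-2-methyloxiran-2-yl]-N-methoxy-N-methylacetamide
Product: 17 2-[(2R,3R)-3-formyl-2-methyloxiran-2-yl]-N-methoxy-N-methylacetamide
Conditions: Dess–Martin periodinane, NaHCO3, CH2Cl2, 0 °C to rt
Reagents that add atoms: none
Why: Neutral Dess–Martin oxidation avoids the base-induced elimination open to a β,γ-epoxy amide (descriptor change at C1 is formal).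

Step 11
Reactants: 17 2-[(2R,3R)-3-formyl-2-methyloxiran-2-yl]-N-methoxy-N-methylacetamide
Product: 18 2-[(2R,3S)-3-ethenyl-2-methyloxiran-2-yl]-N-methoxy-N-methylacetamide
Conditions: Ph3PCH3Br, KN(SiMe3)2, THF, −78 °C to 0 °C
Reagents that add atoms: methyltriphenylphosphonium bromide C[P+](c1ccccc1)(c1ccccc1)c1ccccc1.[Br-]
Why: Wittig methylenation of the epoxy aldehyde installs the vinyl group for ring closure; the non-stabilised ylide reacts with the aldehyde much faster than with the Weinreb amide.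

**Assembly**

Step 12
Reactants: 9 1,1-dibromo-2,2-bis[(tert-butyldimethylsilyloxy)methyl]ethene; 4 (2S,3S)-3-ethenyl-3-methyloxirane-2-carbaldehyde
Product: 20 (1S)-2-bromo-4-(tert-butyldimethylsilyloxy)-3-[(tert-butyldimethylsilyloxy)methyl]-1-[(2R,3S)-3-ethenyl-3-methyloxiran-2-yl]but-2-en-1-ol, via bromolithio carbenoid 19 (not isolated)
Conditions: 9, n-BuLi (1.05 equiv), THF/Et2O/pentane, −105 °C; then 4, −105 to −78 °C; aqueous work-up at −78 °C
Reagents that add atoms: none
Why: Bromine–lithium exchange gives the 1-bromo-1-lithioalkene, which adds to the aldehyde under Felkin–Anh control (attack anti to the oxirane C–O bond) to set C6 as the anti epoxy alcohol, (1S) here and (R) in the target once bromine is replaced by carbon.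

Step 13
Reactants: 20 (1S)-2-bromo-4-(tert-butyldimethylsilyloxy)-3-[(tert-butyldimethylsilyloxy)methyl]-1-[(2R,3S)-3-ethenyl-3-methyloxiran-2-yl]but-2-en-1-ol
Product: 21 O-triethylsilyl ether of 20
Conditions: Et3SiCl, imidazole, CH2Cl2, 0 °C
Reagents that add atoms: triethylsilyl chloride CC[Si](CC)(CC)Cl
Why: Mild silylation masks the C6 hydroxyl for the second lithiation without touching the oxirane.

Step 14
Reactants: 21 O-triethylsilyl ether of 20; 18 2-[(2R,3S)-3-ethenyl-2-methyloxiran-2-yl]-N-methoxy-N-methylacetamide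
Product: 24 5-(tert-butyldimethylsilyloxy)-4-[(tert-butyldimethylsilyloxy)methyl]-1-[(2R,3S)-3-ethenyl-2-methyloxiran-2-yl]-3-[(R)-[(2R,3S)-3-ethenyl-3-methyloxiran-2-yl](triethylsilyloxy)methyl]pent-3-en-2-one, via alkenyllithium 22 (not isolated), via lithium hemiaminal alkoxide 23 (not isolated)
Conditions: 21, t-BuLi (2.1 equiv), Et2O, −78 °C, 15 min; then 18, −78 to −40 °C; aqueous work-up
Reagents that add atoms: none
Why: The second bromine–lithium exchange gives the tetrasubstituted alkenyllithium, and its acylation by the Weinreb amide (chelated tetrahedral intermediate, no over-addition) joins the third fragment through the C7–C8 bond; Et2O at −78 °C keeps silyl migration to carbon slow.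

Step 15
Reactants: 24 (enone from step 14)
Product: 25 (2R)-5-(tert-butyldimethylsilyloxy)-4-[(tert-butyldimethylsilyloxy)methyl]-1-[(2R,3S)-3-ethenyl-2-methyloxiran-2-yl]-3-[(R)-[(2R,3S)-3-ethenyl-3-methyloxiran-2-yl](triethylsilyloxy)methyl]pent-3-en-2-ol
Conditions: (S)-2-methyl-CBS-oxazaborolidine (1 equiv), catecholborane, toluene, −78 °C
Reagents that add atoms: none
Why: Corey–Bakshi–Shibata reduction, with the fully substituted alkenyl group as the large and the CH2 group as the small substituent, sets C8 (R) under reagent control; catecholborane at −78 °C does not hydroborate the vinyl groups.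

Step 16
Reactants: 25 (allylic alcohol from step 15)
Product: 26 (2E)-2-methylbut-2-enoate (tiglate) ester of 25
Conditions: (E)-2-methylbut-2-enoyl chloride, Et3N, DMAP, CH2Cl2, 0 °C to rt
Reagents that add atoms: (E)-2-methylbut-2-enoyl chloride C/C=C(\C)C(Cl)=O
Why: DMAP-catalysed acylation installs the tiglate after the last organolithium step; it also blocks C8-OH so that only C6-OH can lactonise in step 18.

Step 17
Reactants: 26 (tiglate from step 16)
Product: 27 (2R)-1-[(2R,3S)-3-ethenyl-2-methyloxiran-2-yl]-3-[(R)-[(2R,3S)-3-ethenyl-3-methyloxiran-2-yl](hydroxy)methyl]-5-hydroxy-4-(hydroxymethyl)pent-3-en-2-yl (2E)-2-methylbut-2-enoate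
Conditions: Bu4NF/AcOH (1:1, 4 equiv), THF, 0 °C to rt
Reagents that add atoms: none
Why: Buffered fluoride desilylation removes the triethylsilyl and both primary tert-butyldimethylsilyl groups without opening the oxiranes or moving the tiglate.

Step 18
Reactants: 27 (triol from step 17)
Product: 29 (1R)-2-[(2R,3S)-3-ethenyl-2-methyloxiran-2-yl]-1-[(2R)-2-[(2R,3S)-3-ethenyl-3-methyloxiran-2-yl]-4-formyl-5-oxo-2,5-dihydrofuran-3-yl]ethyl (2E)-2-methylbut-2-enoate, via formyl lactol 28 (not isolated)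
Conditions: Cu(MeCN)4OTf (10 mol%), 2,2'-bipyridine (10 mol%), TEMPO (10 mol%), N-methylimidazole (20 mol%), air, MeCN, rt; used crude
Reagents that add atoms: none
Why: Copper/nitroxyl aerobic oxidation turns both primary allylic alcohols into aldehydes, but only the one cis to C6-OH can close to a five-membered lactol, which is oxidised on to the butenolide (oxidative lactonisation), so C12 and C13 are told apart by geometry alone.

Step 19
Reactants: 29 (formyl butenolide from step 18)
Product: 30 (1R)-2-[(2R,3S)-3-ethenyl-2-methyloxiran-2-yl]-1-[(2R)-2-[(2R,3S)-3-ethenyl-3-methyloxiran-2-yl]-4-(hydroxymethyl)-5-oxo-2,5-dihydrofuran-3-yl]ethyl (2E)-2-methylbut-2-enoate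
Conditions: NaBH4, CeCl3·7H2O, MeOH/THF, −78 °C
Reagents that add atoms: none
Why: Luche reduction gives chemoselective 1,2-reduction of the aldehyde in the presence of the lactone, the esters and the hindered tetrasubstituted conjugated alkene.

Step 20
Reactants: 30 (hydroxymethyl butenolide from step 19)
Product: 31 (1R)-1-[(2R)-4-(acetyloxymethyl)-2-[(2R,3S)-3-ethenyl-3-methyloxiran-2-yl]-5-oxo-2,5-dihydrofuran-3-yl]-2-[(2R,3S)-3-ethenyl-2-methyloxiran-2-yl]ethyl (2E)-2-methylbut-2-enoate
Conditions: Ac2O, pyridine, DMAP (cat.), CH2Cl2, 0 °C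
Reagents that add atoms: acetic anhydride CC(=O)OC(C)=O
Why: Simple acetylation of the only free hydroxyl gives the C13 acetate.

Step 21
Reactants: 31 (seco-diene from step 20)
Product: 32 (1S,2Z,4S,5R,6R,8R,10R)-13-acetoxy-1,10:4,5-diepoxy-8-[(2E)-2-methylbut-2-enoyloxy]germacra-2,7(11)-dien-12,6-olide
Conditions: second-generation Grubbs catalyst (H2IMes)(PCy3)Cl2Ru=CHPh (15 mol%), 1,4-benzoquinone (cat.), toluene (1 mM), 80 °C
Reagents that add atoms: none
Why: Ring-closing metathesis of the two vinyl groups, turned towards each other by the two cis-oxiranes and the lactone-locked C6, closes the ten-membered ring with loss of ethene; Z is expected, but the geometry is irrelevant because the alkene is saturated next.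

Step 22
Reactants: 32 (macrocyclic alkene from step 21)
Product: 33 (1S,4S,5R,6R,8R,10R)-13-acetoxy-1,10:4,5-diepoxy-8-[(2E)-2-methylbut-2-enoyloxy]germacr-7(11)-en-12,6-olide (target)
Conditions: 2-nitrobenzenesulfonyl hydrazide, Et3N, CH2Cl2, rt
Reagents that add atoms: none
Why: Diimide reduction (concerted syn transfer of two hydrogens) saturates the strained disubstituted ring alkene without hydrogenolysis of the two allylic oxiranes and faster than the trisubstituted tiglate or the tetrasubstituted butenolide alkene.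

**Compound list**

1 | (2Z)-3-methylpent-2-en-4-yn-1-ol | C#C/C(C)=C\CO | starting material
2 | (2Z)-3-methylpenta-2,4-dien-1-ol | C=C/C(C)=C\CO | intermediate
3 | [(2R,3S)-3-ethenyl-3-methyloxiran-2-yl]methanol | C=C[C@]1(C)O[C@@H]1CO | intermediate
4 | (2S,3S)-3-ethenyl-3-methyloxirane-2-carbaldehyde (fragment A) | C=C[C@]1(C)O[C@@H]1C=O | intermediate
5 | 2-methylidenepropane-1,3-diol | C=C(CO)CO | starting material
6 | 2-methylidenepropane-1,3-diol bis(tert-butyldimethylsilyl) ether | C=C(CO[Si](C)(C)C(C)(C)C)CO[Si](C)(C)C(C)(C)C | intermediate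
7 | ozonide, 3,3-bis[(tert-butyldimethylsilyloxy)methyl]-1,2,4-trioxolane | C1OC(CO[Si](C)(C)C(C)(C)C)(CO[Si](C)(C)C(C)(C)C)OO1 | intermediate
8 | 1,3-bis(tert-butyldimethylsilyloxy)propan-2-one | O=C(CO[Si](C)(C)C(C)(C)C)CO[Si](C)(C)C(C)(C)C | intermediate
9 | 1,1-dibromo-2,2-bis[(tert-butyldimethylsilyloxy)methyl]ethene (fragment B) | BrC(Br)=C(CO[Si](C)(C)C(C)(C)C)CO[Si](C)(C)C(C)(C)C | intermediate
10 | but-2-yn-1-ol | CC#CCO | starting material
11 | cyclic alkenylalanate, sodium 2,2-bis(2-methoxyethoxy)-3-methyl-2,5-dihydro-1,2-oxaaluminol-2-uide | CC1=CCO[Al-]1(OCCOC)OCCOC.[Na+] | intermediate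
12 | (2Z)-3-iodobut-2-en-1-ol | C/C(I)=C/CO | intermediate
13 | 2-bromo-N-methoxy-N-methylacetamide | CON(C)C(=O)CBr | starting material
14 | Reformatsky zinc reagent, bromo[2-[methoxy(methyl)amino]-2-oxoethyl]zinc | CON(C)C(=O)C[Zn]Br | intermediate
15 | (3Z)-5-hydroxy-N-methoxy-N,3-dimethylpent-3-enamide | CON(C)C(=O)C/C(C)=C\CO | intermediate
16 | 2-[(2R,3S)-3-(hydroxymethyl)-2-methyloxiran-2-yl]-N-methoxy-N-methylacetamide | CON(C)C(=O)C[C@@]1(C)O[C@H]1CO | intermediate
17 | 2-[(2R,3R)-3-formyl-2-methyloxiran-2-yl]-N-methoxy-N-methylacetamide | CON(C)C(=O)C[C@@]1(C)O[C@H]1C=O | intermediate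
18 | 2-[(2R,3S)-3-ethenyl-2-methyloxiran-2-yl]-N-methoxy-N-methylacetamide (fragment C) | CON(C)C(=O)C[C@@]1(C)O[C@H]1C=C | intermediate
19 | bromolithio carbenoid, 1-bromo-1-lithio-2,2-bis[(tert-butyldimethylsilyloxy)methyl]ethene | [Li]C(Br)=C(CO[Si](C)(C)C(C)(C)C)CO[Si](C)(C)C(C)(C)C | intermediate
20 | (1S)-2-bromo-4-(tert-butyldimethylsilyloxy)-3-[(tert-butyldimethylsilyloxy)methyl]-1-[(2R,3S)-3-ethenyl-3-methyloxiran-2-yl]but-2-en-1-ol | BrC(=C(CO[Si](C)(C)C(C)(C)C)CO[Si](C)(C)C(C)(C)C)[C@@H](O)[C@H]1O[C@@]1(C)C=C | intermediate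
21 | O-triethylsilyl ether of 20 | BrC(=C(CO[Si](C)(C)C(C)(C)C)CO[Si](C)(C)C(C)(C)C)[C@@H](O[Si](CC)(CC)CC)[C@H]1O[C@@]1(C)C=C | intermediate
22 | alkenyllithium from 21 (Li in place of Br) | [Li]C(=C(CO[Si](C)(C)C(C)(C)C)CO[Si](C)(C)C(C)(C)C)[C@@H](O[Si](CC)(CC)CC)[C@H]1O[C@@]1(C)C=C | intermediate
23 | lithium hemiaminal alkoxide (adduct of 22 to the amide carbonyl of 18) | [Li+].[O-]C(C[C@@]1(C)O[C@H]1C=C)(N(C)OC)C(=C(CO[Si](C)(C)C(C)(C)C)CO[Si](C)(C)C(C)(C)C)[C@@H](O[Si](CC)(CC)CC)[C@H]1O[C@@]1(C)C=C | intermediate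
24 | 5-(tert-butyldimethylsilyloxy)-4-[(tert-butyldimethylsilyloxy)methyl]-1-[(2R,3S)-3-ethenyl-2-methyloxiran-2-yl]-3-[(R)-[(2R,3S)-3-ethenyl-3-methyloxiran-2-yl](triethylsilyloxy)methyl]pent-3-en-2-one | O=C(C[C@@]1(C)O[C@H]1C=C)C(=C(CO[Si](C)(C)C(C)(C)C)CO[Si](C)(C)C(C)(C)C)[C@@H](O[Si](CC)(CC)CC)[C@H]1O[C@@]1(C)C=C | intermediate
25 | (2R)-alcohol of 24, (2R)-5-(tert-butyldimethylsilyloxy)-4-[(tert-butyldimethylsilyloxy)methyl]-1-[(2R,3S)-3-ethenyl-2-methyloxiran-2-yl]-3-[(R)-[(2R,3S)-3-ethenyl-3-methyloxiran-2-yl](triethylsilyloxy)methyl]pent-3-en-2-ol | O[C@H](C[C@@]1(C)O[C@H]1C=C)C(=C(CO[Si](C)(C)C(C)(C)C)CO[Si](C)(C)C(C)(C)C)[C@@H](O[Si](CC)(CC)CC)[C@H]1O[C@@]1(C)C=C | intermediate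
26 | (2E)-2-methylbut-2-enoate (tiglate) ester of 25 | C/C=C(\C)C(=O)O[C@H](C[C@@]1(C)O[C@H]1C=C)C(=C(CO[Si](C)(C)C(C)(C)C)CO[Si](C)(C)C(C)(C)C)[C@@H](O[Si](CC)(CC)CC)[C@H]1O[C@@]1(C)C=C | intermediate
27 | (2R)-1-[(2R,3S)-3-ethenyl-2-methyloxiran-2-yl]-3-[(R)-[(2R,3S)-3-ethenyl-3-methyloxiran-2-yl](hydroxy)methyl]-5-hydroxy-4-(hydroxymethyl)pent-3-en-2-yl (2E)-2-methylbut-2-enoate | C/C=C(\C)C(=O)O[C@H](C[C@@]1(C)O[C@H]1C=C)C(=C(CO)CO)[C@@H](O)[C@H]1O[C@@]1(C)C=C | intermediate
28 | formyl lactol, the 5-hydroxy-2,5-dihydrofuran analogue of 29 (lactol carbon undefined) | C/C=C(\C)C(=O)O[C@H](C[C@@]1(C)O[C@H]1C=C)C1=C(C=O)C(O)O[C@H]1[C@H]1O[C@@]1(C)C=C | intermediate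
29 | (1R)-2-[(2R,3S)-3-ethenyl-2-methyloxiran-2-yl]-1-[(2R)-2-[(2R,3S)-3-ethenyl-3-methyloxiran-2-yl]-4-formyl-5-oxo-2,5-dihydrofuran-3-yl]ethyl (2E)-2-methylbut-2-enoate | C/C=C(\C)C(=O)O[C@H](C[C@@]1(C)O[C@H]1C=C)C1=C(C=O)C(=O)O[C@H]1[C@H]1O[C@@]1(C)C=C | intermediate
30 | 4-(hydroxymethyl) analogue of 29 | C/C=C(\C)C(=O)O[C@H](C[C@@]1(C)O[C@H]1C=C)C1=C(CO)C(=O)O[C@H]1[C@H]1O[C@@]1(C)C=C | intermediate
31 | 4-(acetyloxymethyl) analogue of 29 (seco-diene) | C/C=C(\C)C(=O)O[C@H](C[C@@]1(C)O[C@H]1C=C)C1=C(COC(C)=O)C(=O)O[C@H]1[C@H]1O[C@@]1(C)C=C | intermediate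
32 | (1S,2Z,4S,5R,6R,8R,10R)-13-acetoxy-1,10:4,5-diepoxy-8-[(2E)-2-methylbut-2-enoyloxy]germacra-2,7(11)-dien-12,6-olide | C/C=C(\C)C(=O)O[C@@H]1C[C@@]2(C)O[C@H]2/C=C\[C@]2(C)O[C@@H]2[C@@H]2OC(=O)C(COC(C)=O)=C21 | intermediate
33 | (1S,4S,5R,6R,8R,10R)-13-acetoxy-1,10:4,5-diepoxy-8-[(2E)-2-methylbut-2-enoyloxy]germacr-7(11)-en-12,6-olide | C/C=C(\C)C(=O)O[C@@H]1C[C@@]2(C)O[C@H]2CC[C@]2(C)O[C@@H]2[C@@H]2OC(=O)C(COC(C)=O)=C21 | target

**Step count and risks**

Total step count: 22. Longest linear sequence: 14 steps (steps 1–3 then 12–22; the lines through 5 and through 10 are equally long), which is 14/22 of the total.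

The three steps most likely to fail:

Step 14 (hindered tetrasubstituted alkenyllithium with an enolisable β,γ-epoxy Weinreb amide; competing deprotonation and silyl migration). The fallback sets out from 18 and 21 and comes back at 24. Amide 18 is reduced with i-Bu2AlH (toluene, −78 °C) to 2-[(2R,3S)-3-ethenyl-2-methyloxiran-2-yl]acetaldehyde F1, which is used at once. Alkenyllithium 22, made from 21 as before, adds to this far more electrophilic aldehyde at −78 °C to give the allylic alcohol 25 mixed with its C8 epimer F2. Dess–Martin oxidation of the mixture gives enone 24, and C8 is then set in step 15 as planned.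

Step 18 (the α-formyl butenolide 29 is very electrophilic and its C6–H is acidic, so it may not survive isolation). The fallback sets out from 27 and comes back at 30, with no new compound. Acceptor-driven transfer dehydrogenation with RuH2(PPh3)4 and benzalacetone (2 equiv) in toluene oxidises only the C12-OH/C6-OH pair, because only that lactol is drained irreversibly to the lactone. The isolated C13-OH stays at the alcohol level under the hydrogen-transfer equilibrium, so 29 and step 19 are bypassed.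

Step 21 (ten-membered ring closure between two hindered vinyl oxiranes on a rigid lactone-locked substrate; dimerisation is the likely competitor). The fallback sets out from 26 and comes back at 32: the order of ring construction is inverted, closing the carbocycle on the open-chain silyl ether, where the groups on C6 and C8 can still rotate about the tetrasubstituted alkene. Ring-closing metathesis of 26 (same catalyst, 1 mM) gives the macrocyclic tiglate tris(silyl ether) F3. Bu4NF/AcOH then gives the macrocyclic triol F4, and copper/TEMPO aerobic oxidation gives the macrocyclic formyl butenolide F5. Luche reduction gives the macrocyclic hydroxymethyl butenolide F6, and acetylation gives 32, which goes on to step 22.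

Further compounds
F1 | step 14 | 2-[(2R,3S)-3-ethenyl-2-methyloxiran-2-yl]acetaldehyde | O=CC[C@@]1(C)O[C@H]1C=C
F2 | step 14 | allylic alcohol 25 mixed with its C8 epimer (C8 undefined) | OC(C[C@@]1(C)O[C@H]1C=C)C(=C(CO[Si](C)(C)C(C)(C)C)CO[Si](C)(C)C(C)(C)C)[C@@H](O[Si](CC)(CC)CC)[C@H]1O[C@@]1(C)C=C
F0 | step 18 | none | none
F3 | step 21 | macrocyclic tiglate tris(silyl ether), ring-closed (2Z) form of 26 | C/C=C(\C)C(=O)O[C@@H]1C[C@@]2(C)O[C@H]2/C=C\[C@]2(C)O[C@@H]2[C@H](O[Si](CC)(CC)CC)C1=C(CO[Si](C)(C)C(C)(C)C)CO[Si](C)(C)C(C)(C)C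
F4 | step 21 | macrocyclic triol, desilylated F3 | C/C=C(\C)C(=O)O[C@@H]1C[C@@]2(C)O[C@H]2/C=C\[C@]2(C)O[C@@H]2[C@H](O)C1=C(CO)CO
F5 | step 21 | macrocyclic formyl butenolide, 13-oxo analogue of 32 without the acetate | C/C=C(\C)C(=O)O[C@@H]1C[C@@]2(C)O[C@H]2/C=C\[C@]2(C)O[C@@H]2[C@@H]2OC(=O)C(C=O)=C21
F6 | step 21 | macrocyclic hydroxymethyl butenolide, 13-hydroxy analogue of 32 | C/C=C(\C)C(=O)O[C@@H]1C[C@@]2(C)O[C@H]2/C=C\[C@]2(C)O[C@@H]2[C@@H]2OC(=O)C(CO)=C21
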